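**Retrosynthetic overview**
- Feature: the coumarin carbocycle (C4a, C5, C6, C7, C8, C8a), which carries C4 on C4a, flavone C8 on C6 and oxygen on C7 and C8a, is built rather than bought. It is cut into a two-carbon piece C6–C7 (an ynol ether on flavone C8) and a four-carbon piece C5–C4a–C8a–C8 (C6, C5, C4, C3 of a 4-methoxy-2-pyrone-5-carboxylate).
- Target ⇐ global O-dealkylation ⇐ coumarin lactone ring by Wittig olefination and lactonization of a salicylaldehyde ⇐ aldehyde from the benzoate ester by hydrolysis, thioesterification and Fukuyama reduction.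
- Key disconnection: the 5-aryl-4-ethoxy-2-methoxybenzoate ⇐ [4+2] cycloaddition and loss of CO2 between the 8-(ethoxyethynyl)flavone and the pyrone.
- Ynol ether ⇐ C8 iodination and Negishi alkynylation of 5,7,4'-trimethoxyflavone; pyrone ⇐ dimethyl 3-oxopentanedioate and triethyl orthoformate, then O-methylation.
- Ring order: flavone rings (bought), then the coumarin benzene ring (step 5), then the coumarin lactone ring (step 10).

Key step: step 5

Remark: the aryl–aryl axis has only three small oxygen ortho substituents and the target carries no axial descriptor, so it is treated as freely rotating and no stereocontrol is planned.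
Remark: hydride reagents such as DIBAL-H or LiAlH4 would also attack the flavone C4 carbonyl, so the ester is taken to the aldehyde without a metal hydride, through the acid and the thioester.

**Route**

Step 1
Reactants: 1 5,7-dimethoxy-2-(4-methoxyphenyl)-4H-chromen-4-one (5,7,4'-trimethoxyflavone)
Product: 2 8-iodo-5,7-dimethoxy-2-(4-methoxyphenyl)-4H-chromen-4-one
Conditions: NIS (1.1 equiv), CF3CO2H (0.3 equiv), MeCN, 0 °C to rt, dark
Reagents that add atoms: N-iodosuccinimide, O=C1CCC(=O)N1I
Why: Electrophilic aromatic iodination should go to C8 of ring A, which is activated by O1 and by the 7- and 5-methoxy groups and is less crowded than C6 between two methoxy groups, while C3 and ring B are far less nucleophilic.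

Step 2
Reactants: 2 8-iodo-5,7-dimethoxy-2-(4-methoxyphenyl)-4H-chromen-4-one; 3 ethoxyacetylene
Product: 6 8-(ethoxyethynyl)-5,7-dimethoxy-2-(4-methoxyphenyl)-4H-chromen-4-one, via lithium ethoxyacetylide 4 (not isolated), via ethoxyethynylzinc chloride 5 (not isolated)
Conditions: 3 (1.6 equiv), n-BuLi, THF, −78 °C; ZnCl2, −78 to 0 °C; then 2, Pd(PPh3)4 (5 mol %), THF, rt to 45 °C; chromatography on Et3N-deactivated silica
Reagents that add atoms: n-butyllithium, CCCC[Li] (lithium of 4); zinc dichloride, Cl[Zn]Cl (zinc and chlorine of 5)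
Why: Negishi coupling of the aryl iodide with the alkynylzinc reagent should proceed under mild, weakly basic conditions that leave the flavone carbonyl alone, and the linear alkynyl group meets little hindrance from the two ortho oxygens.

Step 3
Reactants: 7 dimethyl 3-oxopentanedioate; 8 triethyl orthoformate
Product: 10 methyl 4-hydroxy-2-oxo-2H-pyran-5-carboxylate, via dimethyl 2-(ethoxymethylene)-3-oxopentanedioate 9 (not isolated)
Conditions: 8 (1.1 equiv), Ac2O, 130 °C; concentrate; 1 M aq. HCl, rt
Reagents that add atoms: water, O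
Why: Ethoxymethylenation of the active methylene by the orthoformate, followed by acid hydrolysis of the enol ether and lactonization of the resulting enol onto the distal ester, is the established way to 4-hydroxy-2-pyrone-5-carboxylates.

Step 4
Reactants: 10 methyl 4-hydroxy-2-oxo-2H-pyran-5-carboxylate
Product: 11 methyl 4-methoxy-2-oxo-2H-pyran-5-carboxylate
Conditions: Me2SO4 (1.2 equiv), K2CO3, acetone, reflux
Reagents that add atoms: dimethyl sulfate, COS(=O)(=O)OC
Why: Williamson-type O-alkylation of the acidic 4-hydroxy-2-pyrone with a hard methylating agent under weak base should give the 4-methoxy-2-pyrone rather than the C3-methyl or 2-methoxy-4-pyrone isomers.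

Step 5
Reactants: 6 8-(ethoxyethynyl)-5,7-dimethoxy-2-(4-methoxyphenyl)-4H-chromen-4-one; 11 methyl 4-methoxy-2-oxo-2H-pyran-5-carboxylate
Product: 13 methyl 5-[5,7-dimethoxy-2-(4-methoxyphenyl)-4-oxo-4H-chromen-8-yl]-4-ethoxy-2-methoxybenzoate, via 2-oxabicyclo[2.2.2]octadienone cycloadduct 12 (not isolated)
Conditions: 11 (3 equiv), toluene (1 M in 6), 85 °C, sealed tube, Ar
Reagents that add atoms: none
Why: The 2-pyrone is an electron-poor diene (C3=C4–C5=C6, lowered in energy by the lactone carbonyl and the C5 ester) and the ynol ether an electron-rich dienophile, so an inverse-electron-demand [4+2] cycloaddition, probably asynchronous with the bond from the aryl-bearing alkyne carbon to pyrone C6 leading the bond from the ethoxy-bearing carbon to C3, should give the bridged lactone 12, which expels CO2 by retro-[4+2] and delivers the benzene ring directly. The closest known reaction type is the cycloaddition with CO2 loss of coumalate esters (2-pyrone-5-carboxylates) with ynamines, ynol ethers and ketene acetals; the 4-methoxy group of 11 is an extra donor not yet examined in this role, expected to slow the reaction but not to change its course, because C6 remains the β-carbon of an acrylate that also carries the acyloxy oxygen. The six-membered carbocycle is closed by an intermolecular [4+2] cycloaddition that forms two ring bonds (coumarin C5–C6 and C7–C8 in the final numbering), and aromatization by cycloreversion makes the step irreversible. No stereocentre remains: the two bridgehead centres of racemic 12 vanish on loss of CO2, and the new biaryl axis is not expected to be configurationally stable. The selectivity needed is regiochemical and is secured by the polarization of both partners: the nucleophilic β-carbon of the ynol ether, which bears the flavonyl group, attacks the most electrophilic diene terminus C6, placing ethoxy para and the flavonyl group meta to the ester. The temperature is held below about 100 °C, where ethyl ynol ethers begin to lose ethylene by retro-ene reaction, and the easily made pyrone is used in excess at high concentration to compensate.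

Step 6
Reactants: 13 methyl 5-[5,7-dimethoxy-2-(4-methoxyphenyl)-4-oxo-4H-chromen-8-yl]-4-ethoxy-2-methoxybenzoate
Product: 14 5-[5,7-dimethoxy-2-(4-methoxyphenyl)-4-oxo-4H-chromen-8-yl]-4-ethoxy-2-methoxybenzoic acid
Conditions: LiOH·H2O (5 equiv), THF/MeOH/H2O, 45 °C; then 1 M HCl to pH 3
Reagents that add atoms: lithium hydroxide, [Li+].[OH-]
Why: Saponification of the methyl benzoate under mild aqueous hydroxide should leave the aryl ethers and the flavone pyranone ring, which opens only in hot concentrated alkali, intact.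

Step 7
Reactants: 14 5-[5,7-dimethoxy-2-(4-methoxyphenyl)-4-oxo-4H-chromen-8-yl]-4-ethoxy-2-methoxybenzoic acid
Product: 15 S-ethyl 5-[5,7-dimethoxy-2-(4-methoxyphenyl)-4-oxo-4H-chromen-8-yl]-4-ethoxy-2-methoxybenzenecarbothioate
Conditions: EtSH (3 equiv), DCC (1.3 equiv), DMAP (0.1 equiv), CH2Cl2, 0 °C to rt
Reagents that add atoms: ethanethiol, CCS
Why: Steglich-type thioesterification (carbodiimide activation, DMAP acyl transfer) converts the acid into the thioester under neutral conditions that do not touch the flavone.

Step 8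
Reactants: 15 S-ethyl 5-[5,7-dimethoxy-2-(4-methoxyphenyl)-4-oxo-4H-chromen-8-yl]-4-ethoxy-2-methoxybenzenecarbothioate
Product: 16 5-[5,7-dimethoxy-2-(4-methoxyphenyl)-4-oxo-4H-chromen-8-yl]-4-ethoxy-2-methoxybenzaldehyde
Conditions: Et3SiH (3 equiv), Pd/C (10 wt % Pd, 5 mol %), acetone, rt
Reagents that add atoms: none
Why: Fukuyama reduction (insertion of zerovalent palladium into the acyl C–S bond, hydride transfer from the silane, reductive elimination) stops at the aldehyde and spares the flavone carbonyl and its C2–C3 double bond.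

Step 9
Reactants: 16 5-[5,7-dimethoxy-2-(4-methoxyphenyl)-4-oxo-4H-chromen-8-yl]-4-ethoxy-2-methoxybenzaldehyde
Product: 17 4-ethoxy-2-hydroxy-5-[5-hydroxy-7-methoxy-2-(4-methoxyphenyl)-4-oxo-4H-chromen-8-yl]benzaldehyde
Conditions: BCl3 (1 M in CH2Cl2, 4 equiv), CH2Cl2, −78 to 0 °C; H2O quench
Reagents that add atoms: none
Why: Chelation-directed Lewis acid ether cleavage by BCl3 removes only the methyl groups whose oxygen can bind boron together with a neighbouring carbonyl oxygen, that is the methoxy ortho to the aldehyde and the flavone 5-methoxy peri to C4=O, while the ethoxy and the 7- and 4'-methoxy groups should stay.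

Step 10
Reactants: 17 4-ethoxy-2-hydroxy-5-[5-hydroxy-7-methoxy-2-(4-methoxyphenyl)-4-oxo-4H-chromen-8-yl]benzaldehyde
Product: 19 8-(7-ethoxy-2-oxo-2H-chromen-6-yl)-5-hydroxy-7-methoxy-2-(4-methoxyphenyl)-4H-chromen-4-one, via ethyl (E)-2-hydroxycinnamate intermediate 18 (not isolated)
Conditions: Ph3P=CHCO2Et (2.5 equiv), PhNEt2, reflux (about 215 °C), N2
Reagents that add atoms: ethyl (triphenylphosphoranylidene)acetate, CCOC(=O)C=P(c1ccccc1)(c1ccccc1)c1ccccc1
Why: Wittig olefination with the stabilized ylide gives the 2-hydroxycinnamate, and at the reflux temperature of diethylaniline the (E)-alkene isomerizes and lactonizes with loss of ethanol to close the coumarin pyranone ring, the chelated flavone 5-hydroxyl being inert.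

Step 11
Reactants: 19 8-(7-ethoxy-2-oxo-2H-chromen-6-yl)-5-hydroxy-7-methoxy-2-(4-methoxyphenyl)-4H-chromen-4-one
Product: 20 5,7-dihydroxy-8-(7-hydroxy-2-oxo-2H-chromen-6-yl)-2-(4-hydroxyphenyl)-4H-chromen-4-one (target)
Conditions: BBr3 (1 M in CH2Cl2, 12 equiv), CH2Cl2, −78 °C to rt; ice-water quench
Reagents that add atoms: none
Why: Lewis acid ether cleavage with BBr3 removes the two remaining methyl groups and the ethyl group through aryloxy dibromoboranes, and coumarin lactones and flavones are known to survive such dealkylations.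

**Compound list**
1 | 5,7-dimethoxy-2-(4-methoxyphenyl)-4H-chromen-4-one (5,7,4'-trimethoxyflavone) | COc1ccc(-c2cc(=O)c3c(OC)cc(OC)cc3o2)cc1 | starting material
2 | 8-iodo-5,7-dimethoxy-2-(4-methoxyphenyl)-4H-chromen-4-one | COc1ccc(-c2cc(=O)c3c(OC)cc(OC)c(I)c3o2)cc1 | intermediate
3 | ethoxyacetylene | CCOC#C | starting material
4 | lithium ethoxyacetylide | CCOC#C[Li] | intermediate (not isolated)
5 | ethoxyethynylzinc chloride | CCOC#C[Zn]Cl | intermediate (not isolated)
6 | 8-(ethoxyethynyl)-5,7-dimethoxy-2-(4-methoxyphenyl)-4H-chromen-4-one | CCOC#Cc1c(OC)cc(OC)c2c(=O)cc(-c3ccc(OC)cc3)oc12 | intermediate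
7 | dimethyl 3-oxopentanedioate (dimethyl 3-oxoglutarate) | COC(=O)CC(=O)CC(=O)OC | starting material
8 | triethyl orthoformate | CCOC(OCC)OCC | starting material
9 | dimethyl 2-(ethoxymethylene)-3-oxopentanedioate (E/Z mixture) | CCOC=C(C(=O)OC)C(=O)CC(=O)OC | intermediate (not isolated)
10 | methyl 4-hydroxy-2-oxo-2H-pyran-5-carboxylate | COC(=O)c1coc(=O)cc1O | intermediate
11 | methyl 4-methoxy-2-oxo-2H-pyran-5-carboxylate | COC(=O)c1coc(=O)cc1OC | intermediate
12 | methyl 7-[5,7-dimethoxy-2-(4-methoxyphenyl)-4-oxo-4H-chromen-8-yl]-8-ethoxy-5-methoxy-3-oxo-2-oxabicyclo[2.2.2]octa-5,7-diene-6-carboxylate (racemic) | O=C1OC2C(C(=O)OC)=C(OC)C1C(OCC)=C2c3c(OC)cc(OC)c4c(=O)cc(-c5ccc(OC)cc5)oc34 | intermediate (not isolated)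
13 | methyl 5-[5,7-dimethoxy-2-(4-methoxyphenyl)-4-oxo-4H-chromen-8-yl]-4-ethoxy-2-methoxybenzoate | CCOc1cc(OC)c(C(=O)OC)cc1-c1c(OC)cc(OC)c2c(=O)cc(-c3ccc(OC)cc3)oc12 | intermediate
14 | 5-[5,7-dimethoxy-2-(4-methoxyphenyl)-4-oxo-4H-chromen-8-yl]-4-ethoxy-2-methoxybenzoic acid | CCOc1cc(OC)c(C(=O)O)cc1-c1c(OC)cc(OC)c2c(=O)cc(-c3ccc(OC)cc3)oc12 | intermediate
15 | S-ethyl 5-[5,7-dimethoxy-2-(4-methoxyphenyl)-4-oxo-4H-chromen-8-yl]-4-ethoxy-2-methoxybenzenecarbothioate | CCOc1cc(OC)c(C(=O)SCC)cc1-c1c(OC)cc(OC)c2c(=O)cc(-c3ccc(OC)cc3)oc12 | intermediate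
16 | 5-[5,7-dimethoxy-2-(4-methoxyphenyl)-4-oxo-4H-chromen-8-yl]-4-ethoxy-2-methoxybenzaldehyde | CCOc1cc(OC)c(C=O)cc1-c1c(OC)cc(OC)c2c(=O)cc(-c3ccc(OC)cc3)oc12 | intermediate
17 | 4-ethoxy-2-hydroxy-5-[5-hydroxy-7-methoxy-2-(4-methoxyphenyl)-4-oxo-4H-chromen-8-yl]benzaldehyde | CCOc1cc(O)c(C=O)cc1-c1c(OC)cc(O)c2c(=O)cc(-c3ccc(OC)cc3)oc12 | intermediate
18 | ethyl (2E)-3-{4-ethoxy-2-hydroxy-5-[5-hydroxy-7-methoxy-2-(4-methoxyphenyl)-4-oxo-4H-chromen-8-yl]phenyl}prop-2-enoate | CCOC(=O)/C=C/c1cc(-c2c(OC)cc(O)c3c(=O)cc(-c4ccc(OC)cc4)oc23)c(OCC)cc1O | intermediate (not isolated)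
19 | 8-(7-ethoxy-2-oxo-2H-chromen-6-yl)-5-hydroxy-7-methoxy-2-(4-methoxyphenyl)-4H-chromen-4-one | CCOc1cc2oc(=O)ccc2cc1-c1c(OC)cc(O)c2c(=O)cc(-c3ccc(OC)cc3)oc12 | intermediate
20 | 5,7-dihydroxy-8-(7-hydroxy-2-oxo-2H-chromen-6-yl)-2-(4-hydroxyphenyl)-4H-chromen-4-one | O=c1ccc2cc(-c3c(O)cc(O)c4c(=O)cc(-c5ccc(O)cc5)oc34)c(O)cc2o1 | target

**Step count**
Total: 11 steps. Longest linear sequence: 9 steps (steps 1, 2, 5 to 11; the pyrone branch, steps 3, 4, 5 to 11, is equally long).

**Steps most likely to fail**

1. Step 5. The cycloaddition may be too slow below the temperature at which the ethyl ynol ether loses ethylene to an aryl ketene, because the 4-methoxy group weakens the pyrone as an inverse-demand diene. Hydration of the ynol ether by traces of acid would also consume it. The fallback builds the same biaryl bond by Suzuki–Miyaura coupling, sets out from 2 and comes back at 13. Commercial methyl 4-hydroxy-2-methoxybenzoate would be ethylated (EtI, K2CO3, DMF) to methyl 4-ethoxy-2-methoxybenzoate F1. Bromination at C5 (NBS, MeCN) would give methyl 5-bromo-4-ethoxy-2-methoxybenzoate F2. Miyaura borylation (B2pin2, Pd(dppf)Cl2, KOAc, dioxane, 90 °C) would give methyl 4-ethoxy-2-methoxy-5-(4,4,5,5-tetramethyl-1,3,2-dioxaborolan-2-yl)benzoate F3. Coupling of F3 with iodide 2 (Pd(OAc)2, SPhos, K3PO4, toluene/H2O, 100 °C) should give 13, and the route continues at step 6.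

2. Step 2. Oxidative addition and transmetalation at the doubly ortho-substituted iodide may be slow, so that the zinc acetylide decomposes or homocouples first, and the ynol ether may hydrate to the arylacetate during work-up or chromatography. The fallback replaces the zinc acetylide made in the flask by an isolable, neutral tin reagent; it sets out from 2 and 3 and comes back at 6. Ethoxyacetylene 3 would be lithiated and quenched with Bu3SnCl to give tributyl(ethoxyethynyl)stannane F4, purified by distillation. Stille coupling of F4 with 2 (PdCl2(PPh3)2, Et4NCl, DMF, 60 °C) under neutral conditions should give 6.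

3. Step 10. The (E)-cinnamate may fail to isomerize and lactonize completely, or the polyfunctional substrate may degrade at the high temperature needed. The fallback forms the pyranone ring by condensation instead of olefination, sets out from 17 and comes back at 19. Knoevenagel condensation of 17 with Meldrum's acid (piperidinium acetate, EtOH, reflux) closes the lactone directly and should give 7-ethoxy-6-[5-hydroxy-7-methoxy-2-(4-methoxyphenyl)-4-oxo-4H-chromen-8-yl]-2-oxo-2H-chromene-3-carboxylic acid F5. Decarboxylation of F5 (Cu powder, quinoline, 200 °C) should give 19.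

**Further compounds**
F1 | step 5 | methyl 4-ethoxy-2-methoxybenzoate | CCOc1ccc(C(=O)OC)c(OC)c1
F2 | step 5 | methyl 5-bromo-4-ethoxy-2-methoxybenzoate | CCOc1cc(OC)c(C(=O)OC)cc1Br
F3 | step 5 | methyl 4-ethoxy-2-methoxy-5-(4,4,5,5-tetramethyl-1,3,2-dioxaborolan-2-yl)benzoate | CCOc1cc(OC)c(C(=O)OC)cc1B1OC(C)(C)C(C)(C)O1
F4 | step 2 | tributyl(ethoxyethynyl)stannane | CCOC#C[Sn](CCCC)(CCCC)CCCC
F5 | step 10 | 7-ethoxy-6-[5-hydroxy-7-methoxy-2-(4-methoxyphenyl)-4-oxo-4H-chromen-8-yl]-2-oxo-2H-chromene-3-carboxylic acid | CCOc1cc2oc(=O)c(C(=O)O)cc2cc1-c1c(OC)cc(O)c2c(=O)cc(-c3ccc(OC)cc3)oc12
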